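The numbers in the tables stem from a simulated flask for an exercise.

Don't rank these flasks by how they were fed. Your hunch that a slow feed buys J share is the pitfall, because the 30.0 h hold after the last addition is longer than the 25.0 h Monday's run needed. By then Monday's J stood within 0.8 percentage points of its last reading, and Tuesday's J is flat from 5.00 h. Elm's cold feed ends at 20 h too, and elm gets the same hold at 25 °C. So expect thermodynamic, not kinetic, control: one end state and one number.

| flask | L | D | E | temperature | remark | time |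
|---|---|---|---|---|---|---|
| Monday's | 16 mM | 1.1 equiv | 2 equiv | 20 °C | run made earlier |  |
| Tuesday's | 16 mM | 1.1 equiv | 2.8 equiv | 31 °C | run made earlier |  |
| Sunday's | 16 mM | 1.1 equiv | 4.4 equiv | 20 °C | run made earlier |  |
| Friday's | 24 mM | 1.1 equiv | 2 equiv | 31 °C | run made earlier |  |
| maple | 16 mM | 1.10 equiv (in portions, 4, over 20 h) | 2.00 equiv | 25 °C | first portion at the start, last at 20 h | 50 h |
| elm | 16 mM (fed, over 20 h) | 1.10 equiv | 2.00 equiv |  | the addition at −15 °C, then warmed to 25 °C; the feed brings no volume worth counting | 50 h |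
| oak | 16 mM (fed, over 20 h) | 1.10 equiv | 2.00 equiv | 25 °C | all else is in the flask from the start; the feed brings no volume worth counting | 50 h |
| alder | 16 mM | 1.10 equiv (fed, over 20 h) | 2.00 equiv | 25 °C | all else is in the flask from the start; the feed brings no volume worth counting | 50 h |

- Monday's (time / h: J / %, G / %): 4.00: 64.3, 1.2; 8.00: 61.4, 1.0; 15.0: 59.2, 1.2; 25.0: 57.5, 1.9; 48.0: 56.7, 1.2
- Tuesday's (time / h: J / %, G / %): 5.00: 27.6, 2.0; 10.0: 27.3, 2.3; 15.0: 26.9, 1.6; 30.0: 27.7, 1.9; 60.0: 27.2, 1.5
- Sunday's (time / h: J / %, G / %): 12.0: 45.5, 1.3; 25.0: 42.0, 1.3; 40.0: 40.6, 1.0; 50.0: 39.7, 0.6; 60.0: 40.7, 0.9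
- Friday's (time / h: J / %, G / %): 12.0: 40.0, 1.8; 25.0: 39.4, 1.6; 40.0: 40.0, 2.6; 50.0: 39.9, 2.3; 60.0: 39.1, 1.7

(readings scatter by 0.3 percentage points)

- a reading or a percentage of J counts all its forms, free or not

* the flask that comes out highest in share of J in J plus G, or "all alike" when all lie within 1.5 percentage points (maple / elm / oak / alder / all alike)
* share of J in J plus G at the end, maple
* share of J in J plus G at the end, elm
* share of J in J plus G at the end, oak
* share of J in J plus G at the end, alder

Work in the odds G/J, both as fractions of the L charged, and in powers of ten. Take Monday's readings from 15.0 h on: the odds are 0.0248, logarithm −1.61. Tuesday's readings give 0.0680, logarithm −1.17. Their difference is 0.438: the odds gain, the powers of ten that G/J climbs from Monday's run to Tuesday's. Hold it as rough. Tuesday's run differs from Monday's in temperature and also in E, with 2.8 equiv against 2 equiv, while Friday's keeps the recipe's E but has 24 mM of L and reads 0.0504, lower than Tuesday's. Lay the logarithm straight in temperature. 25 °C stands 0.455 of the way along, so my odds are 0.0392 and my J share is 96.2% in each flask.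

The forecast says all alike at 96.5% each, against my 96.2%, holding that “feed history is forgotten”.

Maple, elm, oak and alder end at 95.5%, 95.5%, 95.5% and 95.5%: all alike.

    L + D ⇌ E + J (K = 4.10, k = 0.0760 L mol⁻¹ s⁻¹, Ea = 40.0 kJ mol⁻¹, ΔH = −90.0 kJ mol⁻¹)
    L ⇌ Q (K = 0.480, k = 2.60 × 10⁻⁵ s⁻¹, Ea = 94.0 kJ mol⁻¹, ΔH = −58.0 kJ mol⁻¹)
    J + D ⇌ E + G (K = 0.230, k = 0.0470 L mol⁻¹ s⁻¹, Ea = 61.0 kJ mol⁻¹, ΔH = 16.0 kJ mol⁻¹)
    X ⇌ J, rate k4*(cs4 - [J]) while solid is left; crystals form when [J] > cs4 (solubility = 5.90 mM, k = 0.0140 s⁻¹)
    (constants at 25 °C)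

Maple's G and J at 50.0 h, X counted in J, give odds of 0.0476. That stands 0.0843 powers of ten above my reckoning, against a gain of 0.438. Carry the same gain to the repeat of maple at 0 °C, amounts and time held. That temperature lies −1.82 spans from Monday's, so the odds fall to 0.00396 and the J share reckons at 99.6%. That flask gives 99.7%, with 5.1% of the L still unbound.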